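Readings and results stem from a simulated flask from invented constants, noise included.

How much side product does this flask hold per part of target after 5.0 h and after 15 d, and which of the two leads? In a closed, stirred, isothermal flask, starting material meets reagent, free catalyst and a protic impurity, and gives target and side product. Tuesday's run is this same flask, followed up to 8.00 d.

- Tuesday's: starting material 0.034 M; reagent 0.0408 M; protic impurity 0.0102 M; free catalyst 21 µM; the very flask that is asked about, followed so far
- flask: starting material 0.034 M; reagent 0.0408 M; protic impurity 0.0102 M; free catalyst 21 µM; time 15 d

Tuesday's run (percent of the starting material charged)

| time / d | side product / % | target / % |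
|---|---|---|
| 1.67 | 40.9 | 4.7 |
| 3.00 | 55.0 | 5.7 |
| 5.00 | 64.0 | 7.8 |
| 6.00 | 64.9 | 8.6 |
| 8.00 | 66.0 | 8.1 |

(each reading ± 0.5 percentage points)

- what was read earlier has a scatter of 0.5 percentage points, one standard deviation

* ratio of side product to target at 5.0 h
* ratio of side product to target at 15 d
* which of side product and target there is more of at 15 d

I carry one number, the split S (a selectivity factor): side product over target, each summed over Tuesday's readings, S = 8.33. I pool them because a single target reading carries a scatter of 0.5 percentage points. Tuesday's single ratios go from 8.70 to 8.15 without a clear trend, and side product gains 1.1 points between the last two readings. So I expect S at 15 d, with side product ahead. I also expect S at 5.0 h, though that time lies before the first reading and is an extrapolation.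

The forecast gives 8.8 at 5.0 h and 7.8 at 15 d, with side product ahead: “nothing suggests a crossover”. My S lies between its two numbers .

The flask gives 8.33 and 8.48, with 66.4 % side product against 7.84 % target at 15 d, so the forecast is right.

    starting material + free catalyst → free catalyst + open intermediate (k = 19.0 /M/min)
    starting material + protic impurity → quenched substrate (k = 0.0300 /M/min)
    reagent + catalyst intermediate → free catalyst + target (k = 28.0 /M/min)
    open intermediate → side product (k = 0.00290 /min)
    free catalyst + open intermediate ⇌ catalyst intermediate (K = 24.0 /M, k = 45.0 /M/min)

Open intermediate either becomes side product or is caught by free catalyst as catalyst intermediate, which reagent turns into target or which falls back. Taking away that back reaction moves this flask's ratio at 15 d from 8.48 to 3.24. So I scale S with 1 + b, where b is the rate constant of that back reaction over that of capture by reagent, 1.64 as charged; with the rate constants and free catalyst held, b goes inversely with the reagent charge. A neighbour flask, the same but with reagent at 0.010 M, stands far from the forecast's numbers: S scaled to that charge gives 24.3, and that neighbour flask gives 25.5 at 15 d.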